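## The problem

The target (23) joins two rings through one single bond. C2 of a 7-methoxy-2,3-dihydrobenzofuran, which also carries CH2OH at C3 and a 3-hydroxypropyl chain at C5, is bonded to C1′ of a cyclohexene (ring C1′–C6′) with a cis-diol at C3′ and C4′. The four stereocentres form two pairs, C2/C3 (trans, 2S,3R) and C3′/C4′ (cis, 3′S,4′R). The pairs are separated by the sp2 carbon C1′ and the freely rotating C2–C1′ bond, so neither can be trusted to direct the other, and each needs its own source of absolute configuration. Within a pair, relative control is available: trans at C2/C3 is the thermodynamic arrangement while C2 is epimerisable next to a carbonyl group, and cis at C3′/C4′ is what a suprafacial ring-forming step delivers. The molecule does not tolerate rough treatment: the allylic cis-diol can dehydrate towards an arene under acid, the C2–O1 bond is both an aryl ether and allylic and can ionise, and the trisubstituted alkene and the guaiacol-type arene are open to electrophilic oxidants. The decisive feature is ring C1′–C6′: its double bond C1′=C2′ lies between the substituted carbon C1′ and the allylic carbinol C3′, with the second carbinol C4′ next to it. This is the retron of a Diels–Alder reaction between a 1-oxygenated 3-substituted butadiene (C6′, C1′, C2′, C3′) and a two-carbon dienophile (C4′, C5′) whose activating group sits on C4′ and is later exchanged for oxygen.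

## Retrosynthesis

**23 from 22.** The last operation should only unmask hydroxyl groups, so the four O–acyl bonds are cut to give tetraacetate 22. Acetates are preferred to silyl or benzyl ethers because they all leave under catalytic carbonate in methanol, which spares the allylic diol and the allylic aryl ether; acid or hydrogenolysis would not. The forward step is a mild transesterification.

**22 from 21.** The C4′–O bond is traced back to a C4′–C(acyl) bond. Oxygen insertion (Baeyer–Villiger) retains configuration at the migrating carbon, so the cis relationship is carried into the diol. Direct insertion at the formyl group of aldehyde 19 was set aside for two reasons: a formyl group can also lose hydrogen by migration and end as the acid, and a peracid would not distinguish reliably between the aldehyde and the C1′=C2′ alkene. Methyl ketone 21 has a clear migratory preference (secondary C4′ over methyl) and can be oxidised with a silyl peroxide under Lewis-acid catalysis, which leaves C=C bonds alone. The forward step must insert oxygen without epoxidation and without ionising the allylic acetate.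

**21 from 20 from 19.** The extra methyl carbon is removed by cutting the CH3–C bond. Ketone 21 comes from carbinol 20 by oxidation, and 20 from aldehyde 19 by methyl addition. The forward steps must be selective for the aldehyde beside three acetates and must not cause loss of the β-acetoxy group or epimerisation at C4′.

**19 from 17 and 18 (key disconnection).** C3′–C4′ and C5′–C6′ are cut, which opens the cyclohexene into dienyl acetate 17 and acrolein 18. The neighbouring options are worse. Dihydroxylation of a cyclohexadiene offers no handle for face selection remote from C2, and coupling a preformed chiral cyclohexenyl unit at C2–C1′ needs a separate enantioselective fragment synthesis. The cycloaddition removes a ring and two stereocentres at once, and its regiochemistry is reinforced by both diene substituents. The forward reaction must be endo-selective and catalyst-controlled in the presence of the C2/C3 centres.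

**17 from 15 and 16.** The diene is cut at C1′=C6′ and C2′=C3′. Cross enyne metathesis places the CH2 and CH(OAc) halves of vinyl acetate 16 on the two alkyne carbons of 15. Making the dienyl acetate by enolisation of an enal would cost several more steps and would expose C2–H to base. Alkyne 15 carries no diene and no enol ester. The forward step must give the E enol acetate and tolerate the propargylic ether.

**15 from 13 from 11.** The alkyne C1′≡C2′ comes from the ester carbon of 11 by reduction to aldehyde 12 and one-carbon homologation with a diazophosphonate. The carbonate/methanol medium of that homologation rules out acetates, so 11–13 carry silyl ethers, which are exchanged for acetates (13 to 14 to 15) before the diene is made.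

**11 from 10 from 9.** With an ester on C2 the trans arrangement is thermodynamic, so only C3 needs an enantioselective step. Cis-hydrogenation of the flat, achiral benzofuran 9 sets C3 in 10, and base then moves C2 to give 11. Making C2–C3 by aldol or insertion chemistry would need an arylacetic acid precursor and more steps.

**9 from 6 and 7.** O1–C2 and C2=C3 are cut. The phenol of 6 is alkylated with ethyl bromoacetate 7 to give 8, and intramolecular aldol condensation onto the aryl ketone closes and aromatises the furan in the same operation.

**6 from 5 from 2 and 3; 2 from 1.** The C3–C3a bond is cut. Ortho-hydroxyalkylation of the magnesium phenoxide 4 of phenol 2 with aldehyde 3 brings in C3 together with its CH2O substituent; the para position is blocked by the chain and the other ortho position by the methoxy group. Oxidation of carbinol 5 gives ketone 6. Acylation under strong Lewis acids would not tolerate silyl ethers, and radical bromination of a 3-methylbenzofuran would compete at the benzylic CH2 of the side chain. Phenol 2 is the mono-silyl ether of dihydroconiferyl alcohol 1, which already holds the complete arene substitution pattern.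

## Roads not taken

**Alternative 1: alkyne cyclotrimerisation.** The cut is through the arene at C3a–C7a, C4–C5 and C6–C7. In the forward direction the ynol-ether diyne A2 and the silyl ether of pent-4-yn-1-ol A3 would be cyclotrimerised with Cp*RuCl(cod) to the arylboronate A1, closing the benzene and dihydrofuran rings together; the boronate on C7 would then be oxidised and methylated.
- Merits: two rings in one step, high convergence, and the C7 oxygen placed regiochemically through boron. In rings formed per step this road is ahead of the chosen key step.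
- Weak points: the key step creates none of the four stereocentres. C2, C3, C3′ and C4′ must all be present in A2, a sensitive alkynyl-boronate ynol ether on a carbinol that already carries the finished cyclohexene, so the real stereochemical work is moved into an unspecified multistep synthesis. The unsymmetrical monoyne A3 can enter in two orientations (chain on C5 or C6). Two further steps convert boron into methoxy. An arene is built that commerce supplies fully substituted as 1.
- Comparison: the chosen plan has only one ring closure to set against two, but its key step creates two stereocentres under catalyst control and the route starts from the natural arene.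

**Alternative 2: dirhodium carbenoid C–H insertion.** The cut is C2–C3. The aryldiazoacetate A5 would lose nitrogen at Rh2(S-DOSP)4, a chiral tetracarboxylate of divalent rhodium, and the carbenoid carbon would insert into an O–CH2 hydrogen of the cyclohexenylmethyl ether to give, after base equilibration at C3, the trans ester A4.
- Merits: for the heterocycle alone this is the more direct asymmetric entry and it is well precedented for ether α-C–H bonds. It is convergent, needs no hydrogenation–epimerisation sequence, and sets C2 by the catalyst with C3 following thermodynamically. On this point it is better than the chosen route.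
- Weak points: the C–H bond to be functionalised is allylic and lies next to the C1′=C2′ alkene, so cyclopropanation and ylide pathways compete. The resident 3′,4′ centres make matched and mismatched pairs with the catalyst. The acetonide-protected cyclohexenylmethanol must be made enantiopure on its own.
- Comparison: the chosen plan creates the cyclohexene and both of its stereocentres from acrolein in one catalytic step, needs no chiral cyclohexene building block, and asks no carbenoid to choose between a C–H bond and a neighbouring alkene.

**Alternative 3: trivalent-iodine ring contraction.** The cut is C3–C3a, made by aryl migration. The chroman-4-one A7 would be treated with PhI(OAc)2, trimethyl orthoformate and sulfuric acid in methanol, so that the aryl carbon migrates from the carbonyl carbon to the α-carbon and the pyranone contracts to the methyl ester A6.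
- Merits: the trans relationship and the C3 ester arise in a single step from a C2 centre that is kept. For fixing C2/C3 relative configuration this is better than hydrogenation followed by epimerisation.
- Weak points: an electrophilic trivalent iodine reagent in strong acid and methanol meets a trisubstituted alkene, two allylic acetates and an electron-rich arene, all of which can react. 2-Substituted chromanones racemise by reversible ring opening. The cyclohexene must again be supplied enantiopure.
- Comparison: the chosen plan uses an oxidant only once the alkene is present, and then one that is alkene-tolerant, and it makes the cyclohexene stereocentres catalytically.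

Key step: step 10

Assumption: which antipode of the chiral hydrogenation ligand in step 5 delivers the 3R centre cannot be predicted with confidence; both antipodes are accessible and the one that gives 3R is used.

## Route

Step 1
Reactants: 1 dihydroconiferyl alcohol
Product: 2 4-[3-(tert-butyldimethylsilyloxy)propyl]-2-methoxyphenol
Conditions: TBSCl (1.05 equiv), imidazole, CH2Cl2, 0 °C
Reagents that add atoms: tert-butyldimethylsilyl chloride, CC(C)(C)[Si](C)(C)Cl
Why: Silyl ether formation; the primary aliphatic hydroxyl is the better nucleophile towards the silylimidazolium species than the neutral phenol, which is hydrogen-bonded to the ortho methoxy group, so one equivalent at 0 °C should protect the chain selectively.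

Step 2
Reactants: 2 4-[3-(tert-butyldimethylsilyloxy)propyl]-2-methoxyphenol; 3 (tert-butyldimethylsilyloxy)acetaldehyde
Product: 5 racemic 2-[2-(tert-butyldimethylsilyloxy)-1-hydroxyethyl]-4-[3-(tert-butyldimethylsilyloxy)propyl]-6-methoxyphenol, via bromomagnesium phenoxide 4 (not isolated)
Conditions: EtMgBr (1.0 equiv), Et2O, 0 °C; solvent exchange to CH2Cl2; 3, rt
Reagents that add atoms: none
Why: Ortho-specific hydroxyalkylation of a magnesium phenoxide, in which magnesium bridges the phenoxide and aldehyde oxygens in a six-membered transition state; the para position is blocked and the other ortho position carries OMe, so only C3a can react, and the new carbinol centre is racemic but is removed in step 3.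

Step 3
Reactants: 5 racemic 2-[2-(tert-butyldimethylsilyloxy)-1-hydroxyethyl]-4-[3-(tert-butyldimethylsilyloxy)propyl]-6-methoxyphenol
Product: 6 2-(tert-butyldimethylsilyloxy)-1-{2-hydroxy-3-methoxy-5-[3-(tert-butyldimethylsilyloxy)propyl]phenyl}ethan-1-one
Conditions: MnO2 (activated, excess), CH2Cl2, rt
Reagents that add atoms: none
Why: Manganese dioxide oxidation of a benzylic secondary alcohol, which is selective for the activated carbinol and leaves the silyl ethers and the free phenol untouched.

Step 4
Reactants: 6 2-(tert-butyldimethylsilyloxy)-1-{2-hydroxy-3-methoxy-5-[3-(tert-butyldimethylsilyloxy)propyl]phenyl}ethan-1-one; 7 ethyl bromoacetate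
Product: 9 ethyl 3-[(tert-butyldimethylsilyloxy)methyl]-5-[3-(tert-butyldimethylsilyloxy)propyl]-7-methoxybenzofuran-2-carboxylate, via aryloxyacetate keto ester 8 (not isolated)
Conditions: 7 (1.2 equiv), K2CO3, DMF, rt then 90 °C
Reagents that add atoms: none
Why: Rap–Stoermer-type benzofuran synthesis: the phenoxide is O-alkylated, the ester α-carbon then adds to the aryl ketone in an intramolecular aldol reaction (forming C2–C3), and loss of water is driven by aromatisation of the furan.

Step 5
Reactants: 9 ethyl 3-[(tert-butyldimethylsilyloxy)methyl]-5-[3-(tert-butyldimethylsilyloxy)propyl]-7-methoxybenzofuran-2-carboxylate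
Product: 10 ethyl (2R,3R)-3-[(tert-butyldimethylsilyloxy)methyl]-5-[3-(tert-butyldimethylsilyloxy)propyl]-7-methoxy-2,3-dihydrobenzofuran-2-carboxylate (cis)
Conditions: Ru(cod)(2-methylallyl)2 (5 mol%), 1,3-bis[1-(1-naphthyl)ethyl]-4,5-dihydroimidazolium tetrafluoroborate (single antipode, 10 mol%), KOtBu (15 mol%), hexane, H2 (100 bar), 40 °C
Reagents that add atoms: none
Why: Catalytic asymmetric hydrogenation of the benzofuran C2=C3 bond by a chiral ruthenium–N-heterocyclic carbene catalyst; both hydrogens are delivered to one face (syn addition), which gives the cis ester and sets C3 as R through the catalyst's face selection, while C2 is corrected in step 6.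

Step 6
Reactants: 10 ethyl (2R,3R)-3-[(tert-butyldimethylsilyloxy)methyl]-5-[3-(tert-butyldimethylsilyloxy)propyl]-7-methoxy-2,3-dihydrobenzofuran-2-carboxylate (cis)
Product: 11 ethyl (2S,3R)-3-[(tert-butyldimethylsilyloxy)methyl]-5-[3-(tert-butyldimethylsilyloxy)propyl]-7-methoxy-2,3-dihydrobenzofuran-2-carboxylate (trans)
Conditions: NaOEt (0.2 equiv), EtOH, rt
Reagents that add atoms: none
Why: Base-mediated epimerisation α to the ester; reversible enolisation at C2 funnels the cis isomer into the thermodynamically favoured trans isomer, C3 has no acidic hydrogen and keeps its configuration, and ethoxide in ethanol cannot scramble the ester.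

Step 7
Reactants: 11 ethyl (2S,3R)-3-[(tert-butyldimethylsilyloxy)methyl]-5-[3-(tert-butyldimethylsilyloxy)propyl]-7-methoxy-2,3-dihydrobenzofuran-2-carboxylate (trans)
Product: 13 (2S,3R)-3-[(tert-butyldimethylsilyloxy)methyl]-5-[3-(tert-butyldimethylsilyloxy)propyl]-2-ethynyl-7-methoxy-2,3-dihydrobenzofuran, via 2-carbaldehyde 12 (not isolated)
Conditions: iBu2AlH (1.1 equiv), CH2Cl2, −78 °C; then MeOH, K2CO3, dimethyl (1-diazo-2-oxopropyl)phosphonate, −78 °C to rt
Reagents that add atoms: dimethyl (1-diazo-2-oxopropyl)phosphonate, COP(=O)(OC)C(=[N+]=[N-])C(C)=O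
Why: Partial reduction of the α-alkoxy ester stops at the chelated aluminium hemiacetal, and the released aldehyde is homologated in the same flask by the Ohira–Bestmann reaction (addition of the diazomethylphosphonate anion, loss of phosphate and nitrogen, 1,2-shift of the carbene); any epimerisation of the aldehyde under carbonate can only lead to the favoured trans isomer.

Step 8
Reactants: 13 (2S,3R)-3-[(tert-butyldimethylsilyloxy)methyl]-5-[3-(tert-butyldimethylsilyloxy)propyl]-2-ethynyl-7-methoxy-2,3-dihydrobenzofuran
Product: 15 3-[(2S,3R)-3-(acetoxymethyl)-2-ethynyl-7-methoxy-2,3-dihydrobenzofuran-5-yl]propyl acetate, via diol 14 (not isolated)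
Conditions: Bu4NF, THF, 0 °C to rt; then Ac2O, Et3N, DMAP (cat.)
Reagents that add atoms: acetic anhydride, CC(=O)OC(C)=O
Why: Fluoride cleavage of both silyl ethers followed by acetylation in the same flask; this exchanges a protecting group needed for the hydride and carbonate steps for one that survives the acidic aqueous cycloaddition medium and is removed at the end by methanolysis.

Step 9
Reactants: 15 3-[(2S,3R)-3-(acetoxymethyl)-2-ethynyl-7-methoxy-2,3-dihydrobenzofuran-5-yl]propyl acetate; 16 vinyl acetate
Product: 17 (1E)-3-[(2S,3R)-3-(acetoxymethyl)-5-(3-acetoxypropyl)-7-methoxy-2,3-dihydrobenzofuran-2-yl]buta-1,3-dien-1-yl acetate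
Conditions: 16 (10 equiv), second-generation Grubbs catalyst RuCl2(=CHPh)(PCy3)(H2IMes) (10 mol%), toluene, 80 °C; E isomer separated by chromatography
Reagents that add atoms: none
Why: Cross enyne metathesis of a terminal alkyne with an enol ester: the ruthenium alkylidene adds to the alkyne, the ruthenacyclobutene opens to a vinylcarbene, and turnover with vinyl acetate leaves its CH2 carbon as C6′ and its CH(OAc) carbon as C3′ on the former alkyne carbons C1′ and C2′; the E enol acetate is the more stable isomer and the only one able to serve as a diene.

Step 10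
Reactants: 17 (1E)-3-[(2S,3R)-3-(acetoxymethyl)-5-(3-acetoxypropyl)-7-methoxy-2,3-dihydrobenzofuran-2-yl]buta-1,3-dien-1-yl acetate; 18 acrolein
Product: 19 (1S,6R)-3-[(2S,3R)-3-(acetoxymethyl)-5-(3-acetoxypropyl)-7-methoxy-2,3-dihydrobenzofuran-2-yl]-6-formylcyclohex-2-en-1-yl acetate (C3′ S and C4′ R; acetoxy and formyl cis)
Conditions: 18 (3 equiv), (5S)-5-benzyl-2,2,3-trimethylimidazolidin-4-one hydrochloride (20 mol%), MeNO2–H2O (95:5), 0 °C
Reagents that add atoms: none
Why: Acrolein condenses reversibly with the secondary amine salt to the (E)-iminium ion, whose lowered LUMO adds to the acetoxy diene of 17 in a concerted, asynchronous, normal-demand [4+2] cycloaddition; the closest known reaction type is the iminium-catalysed Diels–Alder reaction of acrolein with 1-acyloxy- and 2-substituted butadienes under the same catalyst. The ring C1′–C6′ closes by cycloaddition in one suprafacial event that forms C3′–C4′ (the leading bond, between the acetoxy-bearing diene terminus and the α-carbon of acrolein) and C5′–C6′. The acetoxy group directs the formyl-bearing carbon to the adjacent position and the C1′ substituent directs it para, so both place CHO on C4′. C4′ is controlled by the catalyst: the benzyl group covers the Re face of the iminium α-carbon, the diene bonds to the Si face, and with the (5S) catalyst this gives 4′R. C3′ is controlled by the endo transition state of the E enol acetate, which places acetoxy and formyl cis and gives 3′S. The step needs endo over exo selectivity and catalyst control over the diene-face bias of the C2 centre; that bias should be weak because C2 sits on a rotatable bond at the non-reacting carbon C1′, and the E geometry of 17 secures both the s-cis conformer and the stereospecific transfer into C3′. Hydrolysis releases 19 and the amine, and the aldehyde is taken on at once to avoid β-elimination of acetic acid.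

Step 11
Reactants: 19 (1S,6R)-3-[(2S,3R)-3-(acetoxymethyl)-5-(3-acetoxypropyl)-7-methoxy-2,3-dihydrobenzofuran-2-yl]-6-formylcyclohex-2-en-1-yl acetate
Product: 20 the 6-(1-hydroxyethyl) carbinol of 19: 3-[(2S,3R)-3-(acetoxymethyl)-5-(3-acetoxypropyl)-7-methoxy-2,3-dihydrobenzofuran-2-yl]-6-(1-hydroxyethyl)cyclohex-2-en-1-yl acetate (ring centres as in 19; both epimers at the new carbinol carbon)
Conditions: MeTi(OiPr)3 (1.5 equiv), THF, −40 to 0 °C
Reagents that add atoms: methyltitanium triisopropoxide, C[Ti](OC(C)C)(OC(C)C)OC(C)C
Why: Chemoselective 1,2-addition of a weakly basic methyltitanium reagent to the aldehyde; acetates are not attacked, the titanium alkoxide is too poorly nucleophilic for acyl migration, and the low basicity avoids enolisation at C4′ and loss of the β-acetoxy group; the new carbinol centre is removed in step 12.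

Step 12
Reactants: 20 the 6-(1-hydroxyethyl) carbinol of 19
Product: 21 (1S,6R)-6-acetyl-3-[(2S,3R)-3-(acetoxymethyl)-5-(3-acetoxypropyl)-7-methoxy-2,3-dihydrobenzofuran-2-yl]cyclohex-2-en-1-yl acetate
Conditions: Dess–Martin periodinane, CH2Cl2, 0 °C to rt
Reagents that add atoms: none
Why: Dess–Martin oxidation of a secondary alcohol under near-neutral conditions, which should not epimerise the ketone at C4′ or disturb the allylic acetate and the alkene.

Step 13
Reactants: 21 (1S,6R)-6-acetyl-3-[(2S,3R)-3-(acetoxymethyl)-5-(3-acetoxypropyl)-7-methoxy-2,3-dihydrobenzofuran-2-yl]cyclohex-2-en-1-yl acetate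
Product: 22 (1R,2S)-4-[(2S,3R)-3-(acetoxymethyl)-5-(3-acetoxypropyl)-7-methoxy-2,3-dihydrobenzofuran-2-yl]cyclohex-3-ene-1,2-diyl diacetate
Conditions: Me3SiOOSiMe3 (2 equiv), Me3SiOTf (10 mol%), CH2Cl2, −78 to −30 °C
Reagents that add atoms: bis(trimethylsilyl) peroxide, C[Si](C)(C)OO[Si](C)(C)C
Why: Baeyer–Villiger oxidation with a silyl peroxide: the Lewis acid promotes addition of the peroxide to the ketone and the silylated Criegee-type adduct rearranges with migration of the secondary carbon C4′ in preference to methyl and with retention of configuration, so the new acetate stays cis to the C3′ acetate; this reagent system is used because it does not epoxidise isolated C=C bonds.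

Step 14
Reactants: 22 (1R,2S)-4-[(2S,3R)-3-(acetoxymethyl)-5-(3-acetoxypropyl)-7-methoxy-2,3-dihydrobenzofuran-2-yl]cyclohex-3-ene-1,2-diyl diacetate
Product: 23 (1R,2S)-4-[(2S,3R)-3-(hydroxymethyl)-5-(3-hydroxypropyl)-7-methoxy-2,3-dihydrobenzofuran-2-yl]cyclohex-3-ene-1,2-diol
Conditions: K2CO3 (cat.), MeOH, rt
Reagents that add atoms: none
Why: Carbonate-catalysed transesterification removes all four acetates as methyl acetate under conditions that touch neither the allylic diol nor the allylic aryl ether, and no stereocentre is affected.

## Compound list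

1 | dihydroconiferyl alcohol, 4-(3-hydroxypropyl)-2-methoxyphenol | COc1cc(CCCO)ccc1O | starting material
2 | 4-[3-(tert-butyldimethylsilyloxy)propyl]-2-methoxyphenol | COc1cc(CCCO[Si](C)(C)C(C)(C)C)ccc1O | intermediate
3 | (tert-butyldimethylsilyloxy)acetaldehyde | O=CCO[Si](C)(C)C(C)(C)C | starting material
4 | bromomagnesium 4-[3-(tert-butyldimethylsilyloxy)propyl]-2-methoxyphenoxide | COc1cc(CCCO[Si](C)(C)C(C)(C)C)ccc1O[Mg]Br | intermediate (not isolated)
5 | racemic 2-[2-(tert-butyldimethylsilyloxy)-1-hydroxyethyl]-4-[3-(tert-butyldimethylsilyloxy)propyl]-6-methoxyphenol | COc1cc(CCCO[Si](C)(C)C(C)(C)C)cc(C(O)CO[Si](C)(C)C(C)(C)C)c1O | intermediate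
6 | 2-(tert-butyldimethylsilyloxy)-1-{2-hydroxy-3-methoxy-5-[3-(tert-butyldimethylsilyloxy)propyl]phenyl}ethan-1-one | COc1cc(CCCO[Si](C)(C)C(C)(C)C)cc(C(=O)CO[Si](C)(C)C(C)(C)C)c1O | intermediate
7 | ethyl bromoacetate | CCOC(=O)CBr | starting material
8 | ethyl 2-{2-[(tert-butyldimethylsilyloxy)acetyl]-6-methoxy-4-[3-(tert-butyldimethylsilyloxy)propyl]phenoxy}acetate | COc1cc(CCCO[Si](C)(C)C(C)(C)C)cc(C(=O)CO[Si](C)(C)C(C)(C)C)c1OCC(=O)OCC | intermediate (not isolated)
9 | ethyl 3-[(tert-butyldimethylsilyloxy)methyl]-5-[3-(tert-butyldimethylsilyloxy)propyl]-7-methoxybenzofuran-2-carboxylate | CCOC(=O)c1oc2c(OC)cc(CCCO[Si](C)(C)C(C)(C)C)cc2c1CO[Si](C)(C)C(C)(C)C | intermediate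
10 | ethyl (2R,3R)-3-[(tert-butyldimethylsilyloxy)methyl]-5-[3-(tert-butyldimethylsilyloxy)propyl]-7-methoxy-2,3-dihydrobenzofuran-2-carboxylate (cis) | COc1cc(CCCO[Si](C)(C)C(C)(C)C)cc2c1O[C@@H](C(=O)OCC)[C@H]2CO[Si](C)(C)C(C)(C)C | intermediate
11 | ethyl (2S,3R)-3-[(tert-butyldimethylsilyloxy)methyl]-5-[3-(tert-butyldimethylsilyloxy)propyl]-7-methoxy-2,3-dihydrobenzofuran-2-carboxylate (trans) | COc1cc(CCCO[Si](C)(C)C(C)(C)C)cc2c1O[C@H](C(=O)OCC)[C@H]2CO[Si](C)(C)C(C)(C)C | intermediate
12 | (2S,3R)-3-[(tert-butyldimethylsilyloxy)methyl]-5-[3-(tert-butyldimethylsilyloxy)propyl]-7-methoxy-2,3-dihydrobenzofuran-2-carbaldehyde | COc1cc(CCCO[Si](C)(C)C(C)(C)C)cc2c1O[C@H](C=O)[C@H]2CO[Si](C)(C)C(C)(C)C | intermediate (not isolated)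
13 | (2S,3R)-3-[(tert-butyldimethylsilyloxy)methyl]-5-[3-(tert-butyldimethylsilyloxy)propyl]-2-ethynyl-7-methoxy-2,3-dihydrobenzofuran | COc1cc(CCCO[Si](C)(C)C(C)(C)C)cc2c1O[C@H](C#C)[C@H]2CO[Si](C)(C)C(C)(C)C | intermediate
14 | 3-[(2S,3R)-2-ethynyl-3-(hydroxymethyl)-7-methoxy-2,3-dihydrobenzofuran-5-yl]propan-1-ol | COc1cc(CCCO)cc2c1O[C@H](C#C)[C@H]2CO | intermediate (not isolated)
15 | 3-[(2S,3R)-3-(acetoxymethyl)-2-ethynyl-7-methoxy-2,3-dihydrobenzofuran-5-yl]propyl acetate | COc1cc(CCCOC(C)=O)cc2c1O[C@H](C#C)[C@H]2COC(C)=O | intermediate
16 | vinyl acetate | C=COC(C)=O | starting material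
17 | (1E)-3-[(2S,3R)-3-(acetoxymethyl)-5-(3-acetoxypropyl)-7-methoxy-2,3-dihydrobenzofuran-2-yl]buta-1,3-dien-1-yl acetate | COc1cc(CCCOC(C)=O)cc2c1O[C@H](C(=C)/C=C/OC(C)=O)[C@H]2COC(C)=O | intermediate
18 | acrolein | C=CC=O | starting material
19 | (1S,6R)-3-[(2S,3R)-3-(acetoxymethyl)-5-(3-acetoxypropyl)-7-methoxy-2,3-dihydrobenzofuran-2-yl]-6-formylcyclohex-2-en-1-yl acetate | COc1cc(CCCOC(C)=O)cc2c1O[C@H](C1=C[C@H](OC(C)=O)[C@H](C=O)CC1)[C@H]2COC(C)=O | intermediate
20 | 3-[(2S,3R)-3-(acetoxymethyl)-5-(3-acetoxypropyl)-7-methoxy-2,3-dihydrobenzofuran-2-yl]-6-(1-hydroxyethyl)cyclohex-2-en-1-yl acetate (ring centres as in 19, carbinol carbon as both epimers) | COc1cc(CCCOC(C)=O)cc2c1O[C@H](C1=C[C@H](OC(C)=O)[C@H](C(C)O)CC1)[C@H]2COC(C)=O | intermediate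
21 | (1S,6R)-6-acetyl-3-[(2S,3R)-3-(acetoxymethyl)-5-(3-acetoxypropyl)-7-methoxy-2,3-dihydrobenzofuran-2-yl]cyclohex-2-en-1-yl acetate | COc1cc(CCCOC(C)=O)cc2c1O[C@H](C1=C[C@H](OC(C)=O)[C@H](C(C)=O)CC1)[C@H]2COC(C)=O | intermediate
22 | (1R,2S)-4-[(2S,3R)-3-(acetoxymethyl)-5-(3-acetoxypropyl)-7-methoxy-2,3-dihydrobenzofuran-2-yl]cyclohex-3-ene-1,2-diyl diacetate | COc1cc(CCCOC(C)=O)cc2c1O[C@H](C1=C[C@H](OC(C)=O)[C@H](OC(C)=O)CC1)[C@H]2COC(C)=O | intermediate
23 | (1R,2S)-4-[(2S,3R)-3-(hydroxymethyl)-5-(3-hydroxypropyl)-7-methoxy-2,3-dihydrobenzofuran-2-yl]cyclohex-3-ene-1,2-diol | COc1cc(CCCO)cc2c1O[C@H](C1=C[C@H](O)[C@H](O)CC1)[C@H]2CO | target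

## Step count and least certain steps

Total step count: 14. Longest linear sequence: 14 steps, from 1 to 23.

**Step 10 (key step).** The likeliest failure is erosion of diastereoselectivity if the diene-face preference imposed by C2 opposes the catalyst-defined endo approach. Slow solvolysis of the enol acetate in the protic acidic medium and β-elimination of acetic acid from the adduct through its enamine with the catalyst are the other risks. The fallback changes the mode of activation and the dienophile. Diene 17 would be combined with methyl vinyl ketone under a triflimide-activated chiral oxazaborolidine (the B-o-tolyl oxazaborolidine of α,α-diphenylprolinol protonated by HNTf2, antipode chosen to give 4′R) in CH2Cl2 at −78 °C. This is a known Lewis-acid-catalysed enantioselective Diels–Alder reaction of enones that runs without water or amine. It sets out from 17 and returns at methyl ketone 21, making steps 11 and 12 unnecessary; no new compound arises (F0).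

**Step 5.** The tetrasubstituted, ester-conjugated C2=C3 bond may be hydrogenated slowly and with poor enantioface discrimination, since it lies at the demanding end of the benzofuran class. The fallback gives up catalysis for reduction and resolution. Benzofuran 9 would be reduced with magnesium in methanol, a conjugate reduction that equilibrates to the trans isomer and transesterifies, to give the racemic trans methyl ester F1. Hydrolysis with LiOH would give the racemic trans acid F2. Crystallisation of its salt with one antipode of 1-phenylethylamine would give the (2S,3R)-acid F3, and ethylation with ethyl iodide and K2CO3 returns to 11.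

**Step 13.** The Lewis acid may ionise the allylic acetate or the allylic aryl ether, and migration of C4′ may be sluggish because of the neighbouring acetoxy group. The fallback oxidises the aldehyde instead of the ketone. Aldehyde 19 would be treated with buffered meta-chloroperbenzoic acid at 0 °C to give the formate F4, (1R,2S)-2-acetoxy-4-[(2S,3R)-3-(acetoxymethyl)-5-(3-acetoxypropyl)-7-methoxy-2,3-dihydrobenzofuran-2-yl]cyclohex-3-en-1-yl formate, which the methanolysis of step 14 would convert into 23. This path is open only if the alkene, deactivated by two allylic C–O bonds, proves slower towards peracid than the formyl group, and it risks some hydrogen migration to the acid.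

**Step 9.** Poor E/Z control and deactivation of the ruthenium catalyst by the enol ester (formation of an unreactive acyloxycarbene) are the likely problems. The fallback builds the diene by carbonyl chemistry. Alkyne 15 would be hydrated with Ph3PAuNTf2 in wet methanol to the methyl ketone F5, 1-[(2S,3R)-3-(acetoxymethyl)-5-(3-acetoxypropyl)-7-methoxy-2,3-dihydrobenzofuran-2-yl]ethan-1-one. Peterson olefination with lithiated N-tert-butyl-2-(trimethylsilyl)acetaldimine and mild acid hydrolysis would give the enal F6, 3-[(2S,3R)-3-(acetoxymethyl)-5-(3-acetoxypropyl)-7-methoxy-2,3-dihydrobenzofuran-2-yl]but-2-enal. Kinetic deprotonation at the methyl group with KOtBu in THF at −78 °C and O-acetylation of the dienolate with acetyl chloride returns to 17.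

**Step 2.** The ortho-hydroxybenzyl alcohol may react further (quinone methide formation and diarylmethane by-products), or conversion may be low with an enolisable aldehyde. The fallback installs the two carbons stepwise. Phenol 2 would be formylated at the free ortho position with MgCl2, Et3N and paraformaldehyde to give the salicylaldehyde F7, 2-hydroxy-3-methoxy-5-[3-(tert-butyldimethylsilyloxy)propyl]benzaldehyde. Wittig methylenation would give the vinylphenol F8, 2-ethenyl-6-methoxy-4-[3-(tert-butyldimethylsilyloxy)propyl]phenol. Dihydroxylation with catalytic OsO4 and N-methylmorpholine N-oxide would give the diol F9, 1-{2-hydroxy-3-methoxy-5-[3-(tert-butyldimethylsilyloxy)propyl]phenyl}ethane-1,2-diol. Selective silylation of its primary hydroxyl with TBSCl and imidazole returns to 5.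

## Further compounds

F0 | step 10 | none | none
F1 | step 5 | racemic methyl trans-3-[(tert-butyldimethylsilyloxy)methyl]-5-[3-(tert-butyldimethylsilyloxy)propyl]-7-methoxy-2,3-dihydrobenzofuran-2-carboxylate | COc1cc(CCCO[Si](C)(C)C(C)(C)C)cc2c1O[C@H](C(=O)OC)[C@H]2CO[Si](C)(C)C(C)(C)C.COc1cc(CCCO[Si](C)(C)C(C)(C)C)cc2c1O[C@@H](C(=O)OC)[C@@H]2CO[Si](C)(C)C(C)(C)C
F2 | step 5 | racemic trans-3-[(tert-butyldimethylsilyloxy)methyl]-5-[3-(tert-butyldimethylsilyloxy)propyl]-7-methoxy-2,3-dihydrobenzofuran-2-carboxylic acid | COc1cc(CCCO[Si](C)(C)C(C)(C)C)cc2c1O[C@H](C(=O)O)[C@H]2CO[Si](C)(C)C(C)(C)C.COc1cc(CCCO[Si](C)(C)C(C)(C)C)cc2c1O[C@@H](C(=O)O)[C@@H]2CO[Si](C)(C)C(C)(C)C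
F3 | step 5 | (2S,3R)-3-[(tert-butyldimethylsilyloxy)methyl]-5-[3-(tert-butyldimethylsilyloxy)propyl]-7-methoxy-2,3-dihydrobenzofuran-2-carboxylic acid | COc1cc(CCCO[Si](C)(C)C(C)(C)C)cc2c1O[C@H](C(=O)O)[C@H]2CO[Si](C)(C)C(C)(C)C
F4 | step 13 | (1R,2S)-2-acetoxy-4-[(2S,3R)-3-(acetoxymethyl)-5-(3-acetoxypropyl)-7-methoxy-2,3-dihydrobenzofuran-2-yl]cyclohex-3-en-1-yl formate | COc1cc(CCCOC(C)=O)cc2c1O[C@H](C1=C[C@H](OC(C)=O)[C@H](OC=O)CC1)[C@H]2COC(C)=O
F5 | step 9 | 1-[(2S,3R)-3-(acetoxymethyl)-5-(3-acetoxypropyl)-7-methoxy-2,3-dihydrobenzofuran-2-yl]ethan-1-one | COc1cc(CCCOC(C)=O)cc2c1O[C@H](C(C)=O)[C@H]2COC(C)=O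
F6 | step 9 | 3-[(2S,3R)-3-(acetoxymethyl)-5-(3-acetoxypropyl)-7-methoxy-2,3-dihydrobenzofuran-2-yl]but-2-enal (alkene isomers) | COc1cc(CCCOC(C)=O)cc2c1O[C@H](C(C)=CC=O)[C@H]2COC(C)=O
F7 | step 2 | 2-hydroxy-3-methoxy-5-[3-(tert-butyldimethylsilyloxy)propyl]benzaldehyde | COc1cc(CCCO[Si](C)(C)C(C)(C)C)cc(C=O)c1O
F8 | step 2 | 2-ethenyl-6-methoxy-4-[3-(tert-butyldimethylsilyloxy)propyl]phenol | COc1cc(CCCO[Si](C)(C)C(C)(C)C)cc(C=C)c1O
F9 | step 2 | racemic 1-{2-hydroxy-3-methoxy-5-[3-(tert-butyldimethylsilyloxy)propyl]phenyl}ethane-1,2-diol | COc1cc(CCCO[Si](C)(C)C(C)(C)C)cc(C(O)CO)c1O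
A1 | alternative 1 | trans-7-(pinacolboryl)-2-(acetonide-protected cis-3,4-dihydroxycyclohex-1-enyl)-3-[(tert-butyldimethylsilyloxy)methyl]-5-[3-(tert-butyldimethylsilyloxy)propyl]-2,3-dihydrobenzofuran | B1(OC(C)(C)C(C)(C)O1)c1cc(CCCO[Si](C)(C)C(C)(C)C)cc2c1O[C@H](C1=C[C@H](OC3(C)C)[C@H](O3)CC1)[C@H]2CO[Si](C)(C)C(C)(C)C
A2 | alternative 1 | ynol-ether diyne: pinacol [2-({1-(acetonide-protected cis-3,4-dihydroxycyclohex-1-enyl)-2-[(tert-butyldimethylsilyloxy)methyl]but-3-yn-1-yl}oxy)ethynyl]boronate | CC1(C)OB(OC1(C)C)C#CO[C@H](C1=C[C@H](OC3(C)C)[C@H](O3)CC1)[C@H](C#C)CO[Si](C)(C)C(C)(C)C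
A3 | alternative 1 | tert-butyldimethyl(pent-4-yn-1-yloxy)silane | C#CCCCO[Si](C)(C)C(C)(C)C
A4 | alternative 2 | ethyl trans-2-(acetonide-protected cis-3,4-dihydroxycyclohex-1-enyl)-7-methoxy-5-[3-(tert-butyldimethylsilyloxy)propyl]-2,3-dihydrobenzofuran-3-carboxylate | COc1cc(CCCO[Si](C)(C)C(C)(C)C)cc2c1O[C@H](C1=C[C@H](OC3(C)C)[C@H](O3)CC1)[C@H]2C(=O)OCC
A5 | alternative 2 | ethyl 2-diazo-2-{2-[(acetonide-protected cis-3,4-dihydroxycyclohex-1-enyl)methoxy]-3-methoxy-5-[3-(tert-butyldimethylsilyloxy)propyl]phenyl}acetate | COc1cc(CCCO[Si](C)(C)C(C)(C)C)cc(C(=[N+]=[N-])C(=O)OCC)c1OCC1=C[C@H](OC3(C)C)[C@H](O3)CC1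
A6 | alternative 3 | methyl trans-2-(cis-3,4-diacetoxycyclohex-1-enyl)-5-(3-acetoxypropyl)-7-methoxy-2,3-dihydrobenzofuran-3-carboxylate | COc1cc(CCCOC(C)=O)cc2c1O[C@H](C1=C[C@H](OC(C)=O)[C@H](OC(C)=O)CC1)[C@H]2C(=O)OC
A7 | alternative 3 | (2S)-2-(cis-3,4-diacetoxycyclohex-1-enyl)-6-(3-acetoxypropyl)-8-methoxychroman-4-one | COc1cc(CCCOC(C)=O)cc2c1O[C@H](C1=C[C@H](OC(C)=O)[C@H](OC(C)=O)CC1)CC2=O
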